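**Strategy.** The route rests on cutting ring C of the lower flavan unit at its two bonds to ring A, C4–C4a and O1–C8a. In one operation an ortho-fluoroaryl Grignard reagent (nucleophilic at the future C4a, electrophilic at the fluorinated future C8a) is annulated onto an erythro epoxy alcohol that supplies O1, C2, C3 and C4 with both stereocentres already in place: copper-catalysed epoxide opening, then fluoride displacement by the benzylic alkoxide. The step exploits the ortho relationship of the C4 methylene and the O1 ether on ring A. The resulting tri-O-benzyl fisetinidol serves twice, as nucleophile and, after C4 oxidation, as electrophile for the C4–C6 interflavan bond.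

Key step: step 3

Remarks and assumptions:
- Flavan numbering (O1, C2, C3, C4, C4a, C5 to C8, C8a) is used for each unit.
- The target is read as the 2,3-trans-3,4-trans dimer of two (2R,3S)-fisetinidol units, joined from C4 (R, aryl trans to the 3-hydroxyl) of the upper unit to C6 of the lower unit.
- The C4 configuration of 8 is assumed and drawn as 4S (alkoxy trans to the C2 aryl group). It is erased when C4 is ionised in step 5.
- Compounds 1 and 4 are taken as catalogue compounds.

Step 1
Reactants: 1 3,4-bis(benzyloxy)benzaldehyde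
Product: 2 rac-1-[3,4-bis(benzyloxy)phenyl]prop-2-en-1-ol
Conditions: vinylMgBr (1.2 equiv), THF, −78 → 0 °C; aq NH4Cl
Reagents that add atoms: vinylmagnesium bromide, C=C[Mg]Br
Why: Grignard 1,2-addition to an aromatic aldehyde should give the aryl vinyl carbinol; the new carbinol centre is formed racemic on purpose, because step 2 resolves it.

Step 2
Reactants: 2 rac-1-[3,4-bis(benzyloxy)phenyl]prop-2-en-1-ol
Product: 3 (R)-[3,4-bis(benzyloxy)phenyl][(2S)-oxiran-2-yl]methanol (erythro)
Conditions: Ti(OiPr)4 (10 mol%), D-(−)-diisopropyl tartrate (15 mol%), t-BuOOH (0.6 equiv), 4 Å MS, CH2Cl2, −20 °C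
Reagents that add atoms: tert-butyl hydroperoxide, CC(C)(C)OO
Why: Sharpless kinetic resolution by asymmetric epoxidation: with the D-(−)-tartrate catalyst the S enantiomer of 2 is the matched one and is epoxidised on the face that gives the erythro epoxy alcohol, so the carbinol centre is selected from the racemate and the oxirane centre is set by the catalyst; the R enantiomer of 2 stays behind and is removed by chromatography.

Step 3
Reactants: 4 4-(benzyloxy)-1-bromo-2-fluorobenzene; 3 (R)-[3,4-bis(benzyloxy)phenyl][(2S)-oxiran-2-yl]methanol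
Product: 7 (2R,3S)-7-(benzyloxy)-2-[3,4-bis(benzyloxy)phenyl]-3,4-dihydro-2H-chromen-3-ol, via aryl Grignard reagent 5 (not isolated), via ring-opened fluoroaryl diol 6 (not isolated)
Conditions: 4 (1.2 equiv), i-PrMgCl·LiCl, THF, 0 °C; then chloromagnesium alkoxide of 3 (from 3 and i-PrMgCl·LiCl, 1.0 equiv, THF, −40 °C), CuBr·SMe2 (10 mol%), −30 → 0 °C; then KOt-Bu (4 equiv), DMF, 70 °C; aq NH4Cl
Reagents that add atoms: none
Why: Bromine–magnesium exchange on 4 gives 5, whose carbon–magnesium bond lies ortho to a carbon–fluorine bond that is inert at 0 °C, so one arene carries the nucleophilic future C4a and the electrophilic future C8a; copper-catalysed attack of 5 on the unsubstituted epoxide carbon of 3 forms C4–C4a and gives 6 as its dialkoxide, and after metal exchange with KOt-Bu in DMF the benzylic alkoxide displaces fluoride at C8a by addition–elimination through a Meisenheimer-type adduct, forming O1–C8a. The closest known reaction types are the copper-catalysed opening of terminal epoxides by aryl Grignard reagents and the intramolecular nucleophilic aromatic substitution of a fluoroarene by an alkoxide that closes the pyran ring of flavan-3-ols, here run in one flask. Ring C closes as a six-membered ring by attack of O1 on the fluorine-bearing carbon of ring A, exo with respect to the departing C–F bond. No stereocentre is created: C2 keeps its configuration because its C–O bond is never broken, and C3 keeps its configuration because only the CH2 terminus of the epoxide is attacked, so the erythro relationship of 3 becomes the (2R,3S) trans relationship of 7. The step needs terminal over internal epoxide opening, which sterics under copper catalysis should secure, and six- over five-membered ether closure, which should follow because the C3 alkoxide could reach C8a only through a strained two-atom tether whereas the C2 alkoxide can approach perpendicular to ring A; the benzyloxy group is meta to fluorine and does not deactivate the substitution.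

Step 4
Reactants: 7 (2R,3S)-7-(benzyloxy)-2-[3,4-bis(benzyloxy)phenyl]-3,4-dihydro-2H-chromen-3-ol
Product: 8 (2R,3S,4S)-7-(benzyloxy)-2-[3,4-bis(benzyloxy)phenyl]-4-(2-ethoxyethoxy)-3,4-dihydro-2H-chromen-3-ol
Conditions: DDQ (2 equiv), 2-ethoxyethanol (5 equiv), CH2Cl2, 23 °C
Reagents that add atoms: 2-ethoxyethanol, CCOCCO
Why: Benzylic oxidation by hydride abstraction with DDQ at C4 should be favoured because the resulting cation is stabilised by O1 (ortho) and the 7-benzyloxy group (para) on ring A, and the alcohol traps it as the C4 ether; the C4 configuration is of no consequence for step 5.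

Step 5
Reactants: 8 (2R,3S,4S)-7-(benzyloxy)-2-[3,4-bis(benzyloxy)phenyl]-4-(2-ethoxyethoxy)-3,4-dihydro-2H-chromen-3-ol; 7 (2R,3S)-7-(benzyloxy)-2-[3,4-bis(benzyloxy)phenyl]-3,4-dihydro-2H-chromen-3-ol (4 equiv)
Product: 9 hexa-O-benzyl ether of the target (2,3-trans-3,4-trans upper unit bonded from C4 to C6 of the lower unit; all six phenols benzylated, both 3-hydroxyls free)
Conditions: TMSOTf (0.2 equiv), CH2Cl2, −78 → −30 °C; Et3N
Reagents that add atoms: none
Why: TMSOTf ionises the C4 ether of 8 to a benzylic cation, and ring A of 7 captures it in a Friedel–Crafts alkylation at C6, which is para to O1, ortho to the benzyloxy group and less hindered than C8 between the two oxygens; the new C4 stereocentre is set by the substrate, the arene approaching the face opposite the C3 hydroxyl (3,4-trans), and the excess of 7 should hold back chain growth and is recovered.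

Step 6
Reactants: 9 hexa-O-benzyl ether of the target
Product: 10 (2R,3S,4R)-2-(3,4-dihydroxyphenyl)-4-[(2R,3S)-2-(3,4-dihydroxyphenyl)-3,7-dihydroxy-3,4-dihydro-2H-chromen-6-yl]-3,4-dihydro-2H-chromene-3,7-diol
Conditions: H2 (1 atm), Pd(OH)2/C, THF–MeOH, 23 °C
Reagents that add atoms: none
Why: Catalytic hydrogenolysis should cleave the six aryl benzyl ethers, while the C4–C6 bond and the ring C–O bonds have no leaving group under these neutral conditions and no stereocentre is touched.

**Compound list**

1 | 3,4-bis(benzyloxy)benzaldehyde | O=Cc1ccc(OCc2ccccc2)c(OCc2ccccc2)c1 | starting material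
2 | rac-1-[3,4-bis(benzyloxy)phenyl]prop-2-en-1-ol | OC(C=C)c1ccc(OCc2ccccc2)c(OCc2ccccc2)c1 | intermediate
3 | (R)-[3,4-bis(benzyloxy)phenyl][(2S)-oxiran-2-yl]methanol | O[C@H](c1ccc(OCc2ccccc2)c(OCc2ccccc2)c1)[C@@H]1CO1 | intermediate
4 | 4-(benzyloxy)-1-bromo-2-fluorobenzene | Fc1cc(OCc2ccccc2)ccc1Br | starting material
5 | [4-(benzyloxy)-2-fluorophenyl]magnesium chloride (LiCl complex) | Fc1cc(OCc2ccccc2)ccc1[Mg]Cl | intermediate
6 | (1R,2S)-1-[3,4-bis(benzyloxy)phenyl]-3-[4-(benzyloxy)-2-fluorophenyl]propane-1,2-diol (present as its dialkoxide) | O[C@H](c1ccc(OCc2ccccc2)c(OCc2ccccc2)c1)[C@@H](O)Cc1ccc(OCc2ccccc2)cc1F | intermediate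
7 | (2R,3S)-7-(benzyloxy)-2-[3,4-bis(benzyloxy)phenyl]-3,4-dihydro-2H-chromen-3-ol | c1ccccc1COc1ccc2c(c1)O[C@H](c1ccc(OCc3ccccc3)c(OCc3ccccc3)c1)[C@@H](O)C2 | intermediate
8 | (2R,3S,4S)-7-(benzyloxy)-2-[3,4-bis(benzyloxy)phenyl]-4-(2-ethoxyethoxy)-3,4-dihydro-2H-chromen-3-ol | c1ccccc1COc1ccc2c(c1)O[C@H](c1ccc(OCc3ccccc3)c(OCc3ccccc3)c1)[C@@H](O)[C@H]2OCCOCC | intermediate
9 | hexa-O-benzyl ether of the target (both 3-hydroxyls free) | c1ccccc1COc1ccc2c(c1)O[C@H](c1ccc(OCc3ccccc3)c(OCc3ccccc3)c1)[C@@H](O)[C@@H]2c1cc2c(cc1OCc1ccccc1)O[C@H](c1ccc(OCc3ccccc3)c(OCc3ccccc3)c1)[C@@H](O)C2 | intermediate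
10 | (2R,3S,4R)-2-(3,4-dihydroxyphenyl)-4-[(2R,3S)-2-(3,4-dihydroxyphenyl)-3,7-dihydroxy-3,4-dihydro-2H-chromen-6-yl]-3,4-dihydro-2H-chromene-3,7-diol | Oc1ccc2c(c1)O[C@H](c1ccc(O)c(O)c1)[C@@H](O)[C@@H]2c1cc2c(cc1O)O[C@H](c1ccc(O)c(O)c1)[C@@H](O)C2 | target

Total step count: 6.
Longest linear sequence: 6 steps (1 → 2 → 3 → 7 → 8 → 9 → 10).

**Steps most likely to fail**

Step 3. The one-flask annulation may fail in several ways. The fluoroaryl Grignard reagent may lose fluoride (aryne formation) before it meets the epoxide. The unprotected epoxy alkoxide may undergo base-induced epoxide migration. The fluoride displacement may stall on magnesium-bound alkoxides, or be diverted to five-membered closure by the C3 oxygen. The fallback separates the two bond formations and gives each oxygen its own protecting group. It sets out from 3 and 4 and comes back at 7. Compound 3 is silylated (TBSCl, imidazole, DMF) to the tert-butyldimethylsilyl ether F1. Compound 4 is lithiated (n-BuLi, THF, −78 °C) and added to F1 with BF3·OEt2 at −78 °C, which should give the fluoroaryl secondary alcohol F2. The new hydroxyl is capped (MOMCl, i-Pr2NEt, CH2Cl2) to the methoxymethyl ether F3. TBAF in THF then frees the benzylic alcohol F4. KH in DMF closes the pyran ring by fluoride displacement to the 3-O-methoxymethyl flavan F5. HCl in MeOH removes the acetal and returns to 7.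

Step 5. The coupling may suffer from poor site selectivity between C6 and C8 of the nucleophile, from attack on the face syn to the C3 hydroxyl, and from chain growth because the electrophile carries a nucleophilic ring A of its own. The fallback sets out from 7 and 8 and comes back at 10. It uses a nucleophile with free phenols, which is far more reactive than any benzylated ring A and follows the intrinsic C6 preference of resorcinol-type flavans. Compound 7 is hydrogenolysed (H2, Pd(OH)2/C, THF–MeOH) to (2R,3S)-fisetinidol F6. F6 (3 equiv) is condensed with 8 (BF3·OEt2, THF–CH2Cl2, 0 °C), which should give the dimer benzylated only in its upper unit F7. Hydrogenolysis of F7 under the conditions of step 6 gives 10.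

Step 4. The oxidation may be diverted by hydride abstraction at C2, which is a dialkoxybenzyl ether carbon, or by over-oxidation of the product. The fallback carries the C4 oxygen in from a dihydroflavonol and needs no C–H oxidation. It sets out from 7, which is kept as the nucleophile, and comes back at 9. Purchased (2R,3R)-fustin is benzylated at its three phenols (BnBr, K2CO3, DMF) to the tri-O-benzyl dihydroflavonol F8. Reduction of the ketone (NaBH4, THF–EtOH, 0 °C) should give the 2,3-trans-3,4-trans flavan-3,4-diol F9. F9 ionises at C4 under the Lewis acid of step 5 and is captured by 7 (4 equiv) to return to 9.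

Further compounds
F1 | step 3 | tert-butyldimethylsilyl ether of 3, (R)-carbinol, (S)-oxirane | CC(C)(C)[Si](C)(C)O[C@H](c1ccc(OCc2ccccc2)c(OCc2ccccc2)c1)[C@@H]1CO1
F2 | step 3 | (1R,2S)-1-[3,4-bis(benzyloxy)phenyl]-3-[4-(benzyloxy)-2-fluorophenyl]-1-(tert-butyldimethylsilyloxy)propan-2-ol | CC(C)(C)[Si](C)(C)O[C@H](c1ccc(OCc2ccccc2)c(OCc2ccccc2)c1)[C@@H](O)Cc1ccc(OCc2ccccc2)cc1F
F3 | step 3 | 2-O-methoxymethyl ether of F2 | CC(C)(C)[Si](C)(C)O[C@H](c1ccc(OCc2ccccc2)c(OCc2ccccc2)c1)[C@@H](OCOC)Cc1ccc(OCc2ccccc2)cc1F
F4 | step 3 | (1R,2S)-1-[3,4-bis(benzyloxy)phenyl]-3-[4-(benzyloxy)-2-fluorophenyl]-2-(methoxymethoxy)propan-1-ol | O[C@H](c1ccc(OCc2ccccc2)c(OCc2ccccc2)c1)[C@@H](OCOC)Cc1ccc(OCc2ccccc2)cc1F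
F5 | step 3 | (2R,3S)-7-(benzyloxy)-2-[3,4-bis(benzyloxy)phenyl]-3-(methoxymethoxy)-3,4-dihydro-2H-chromene | c1ccccc1COc1ccc2c(c1)O[C@H](c1ccc(OCc3ccccc3)c(OCc3ccccc3)c1)[C@@H](OCOC)C2
F6 | step 5 | (2R,3S)-fisetinidol, (2R,3S)-2-(3,4-dihydroxyphenyl)-3,4-dihydro-2H-chromene-3,7-diol | Oc1ccc2c(c1)O[C@H](c1ccc(O)c(O)c1)[C@@H](O)C2
F7 | step 5 | target dimer with the three phenols of the upper unit benzylated | c1ccccc1COc1ccc2c(c1)O[C@H](c1ccc(OCc3ccccc3)c(OCc3ccccc3)c1)[C@@H](O)[C@@H]2c1cc2c(cc1O)O[C@H](c1ccc(O)c(O)c1)[C@@H](O)C2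
F8 | step 4 | (2R,3R)-7-(benzyloxy)-2-[3,4-bis(benzyloxy)phenyl]-3-hydroxy-2,3-dihydro-4H-chromen-4-one | O=C1c2ccc(OCc3ccccc3)cc2O[C@H](c2ccc(OCc3ccccc3)c(OCc3ccccc3)c2)[C@H]1O
F9 | step 4 | (2R,3S,4R)-7-(benzyloxy)-2-[3,4-bis(benzyloxy)phenyl]-3,4-dihydro-2H-chromene-3,4-diol | c1ccccc1COc1ccc2c(c1)O[C@H](c1ccc(OCc3ccccc3)c(OCc3ccccc3)c1)[C@@H](O)[C@@H]2O
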